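**Strategy.** Everything rests on disconnecting the C4–C4a bond of ring C. The C4 carbonyl sits on C4a of ring A, a carbon next to the O1-bearing C8a and para to the C7 oxygen, which is the position a resorcinol diether offers most readily to an electrophile. An intramolecular Friedel–Crafts acylation therefore closes the chromanone in one operation from an (R)-3-aryloxy-2-arylpropanoic acid in which C3 is already set by an Evans alkylation. The acid carries three TIPS ethers and a C5' bromine that stands in for the acid-sensitive geranyl chain; a neutral Stille coupling and buffered fluoride deprotection complete the route.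

Key step: step 9

Remark (assumption): C3 of an isoflavanone is an enolisable, retro-oxa-Michael-prone α-aryl ketone centre, so it is assumed to tolerate only neutral or weakly acidic handling, and all steps after ring closure avoid base. The CIP order at this carbon (C=O > CH2O > aryl) is the same from imide to target, so the (S)-benzyl auxiliary, which gives the (R)-acid, leads to the (3R)-isoflavanone.

Step 1
Reactants: 1 2,4-dihydroxyphenylacetic acid
Product: 2 2-(5-bromo-2,4-dihydroxyphenyl)acetic acid
Conditions: NBS (1.0 equiv), MeCN, −20 to 0 °C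
Reagents that add atoms: N-bromosuccinimide, O=C1CCC(=O)N1Br
Why: Electrophilic aromatic bromination of the resorcinol ring should go to C5, which is para to the 2-OH and ortho to the 4-OH and less hindered than C3 between the two hydroxyls, while one equivalent of NBS at low temperature limits dibromination.

Step 2
Reactants: 2 2-(5-bromo-2,4-dihydroxyphenyl)acetic acid
Product: 4 2-[5-bromo-2,4-bis(triisopropylsilyloxy)phenyl]acetic acid, via triisopropylsilyl ester 3 (not isolated)
Conditions: TIPSCl (3.5 equiv), imidazole, DMF, rt; then K2CO3, MeOH–THF–H2O, 0 °C; 1 M HCl to pH 3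
Reagents that add atoms: triisopropylsilyl chloride, CC(C)[Si](Cl)(C(C)C)C(C)C
Why: Imidazole-mediated silylation caps both phenols and the carboxyl group, and the silyl ester, far more labile than the hindered aryl TIPS ethers, should then be cleaved selectively by brief carbonate hydrolysis.

Step 3
Reactants: 4 2-[5-bromo-2,4-bis(triisopropylsilyloxy)phenyl]acetic acid; 5 (S)-4-benzyl-2-oxazolidinone
Product: 7 (S)-4-benzyl-3-{2-[5-bromo-2,4-bis(triisopropylsilyloxy)phenyl]acetyl}oxazolidin-2-one, via mixed pivalic anhydride 6 (not isolated)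
Conditions: PivCl, Et3N, THF, −20 °C; then 5, LiCl, −20 °C to rt
Reagents that add atoms: none
Why: N-Acylation of the oxazolidinone through a mixed pivalic anhydride under LiCl/Et3N activation is a standard one-pot procedure, the hindered pivaloyl carbonyl directing attack to the arylacetyl carbonyl.

Step 4
Reactants: 8 resorcinol
Product: 9 3-(triisopropylsilyloxy)phenol
Conditions: resorcinol (3 equiv), TIPSCl (1 equiv), imidazole, DMF, 0 °C to rt
Reagents that add atoms: triisopropylsilyl chloride, CC(C)[Si](Cl)(C(C)C)C(C)C
Why: Statistical mono-silylation of a symmetrical diphenol, in which excess resorcinol (removed by aqueous washing) suppresses the bis-silyl ether.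

Step 5
Reactants: 9 3-(triisopropylsilyloxy)phenol
Product: 10 triisopropyl{3-[(methylsulfanyl)methoxy]phenoxy}silane
Conditions: NaH, DMF, 0 °C; ClCH2SMe, NaI (cat.), rt
Reagents that add atoms: chloromethyl methyl sulfide, CSCCl
Why: Williamson O-alkylation of the phenoxide with the reactive α-chloro sulfide, helped by iodide catalysis, should give the aryl methylthiomethyl ether, while the bulk of TIPS slows silyl transfer between phenoxides.

Step 6
Reactants: 10 triisopropyl{3-[(methylsulfanyl)methoxy]phenoxy}silane
Product: 11 [3-(chloromethoxy)phenoxy]triisopropylsilane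
Conditions: SO2Cl2 (1.0 equiv), CH2Cl2, −78 to 0 °C; cyclohexene; volatiles removed, used crude
Reagents that add atoms: sulfuryl chloride, O=S(=O)(Cl)Cl
Why: S-Chlorination of the sulfide and collapse of the chlorosulfonium salt is the known conversion of methylthiomethyl ethers into chloromethyl ethers; sulfur should react far faster than the arene at −78 °C, and cyclohexene traps the MeSCl that would otherwise sulfenylate the ring.

Step 7
Reactants: 7 (S)-4-benzyl-3-{2-[5-bromo-2,4-bis(triisopropylsilyloxy)phenyl]acetyl}oxazolidin-2-one; 11 [3-(chloromethoxy)phenoxy]triisopropylsilane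
Product: 13 (S)-4-benzyl-3-{(R)-2-[5-bromo-2,4-bis(triisopropylsilyloxy)phenyl]-3-[3-(triisopropylsilyloxy)phenoxy]propanoyl}oxazolidin-2-one, via trichlorotitanium enolate 12 (not isolated)
Conditions: TiCl4 (1.05 equiv), i-Pr2NEt (1.1 equiv), CH2Cl2, 0 °C; then 11 (1.5 equiv), 0 °C; aq. NH4Cl
Reagents that add atoms: none
Why: Evans asymmetric alkylation of a chelated (Z)-titanium enolate with an α-chloro ether, as practised with benzyl chloromethyl ether: the benzyl group of the (S)-auxiliary shields one enolate face, so the CH2OAr unit should enter anti to it and set the new centre as R (C=O > CH2OAr > aryl).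

Step 8
Reactants: 13 (S)-4-benzyl-3-{(R)-2-[5-bromo-2,4-bis(triisopropylsilyloxy)phenyl]-3-[3-(triisopropylsilyloxy)phenoxy]propanoyl}oxazolidin-2-one
Product: 15 (R)-2-[5-bromo-2,4-bis(triisopropylsilyloxy)phenyl]-3-[3-(triisopropylsilyloxy)phenoxy]propanoic acid, via peroxy acid 14 (not isolated)
Conditions: LiOH, 30% H2O2, THF–H2O, 0 °C; then Na2SO3; 1 M HCl to pH 3
Reagents that add atoms: hydrogen peroxide, OO
Why: Evans hydroperoxide cleavage, in which LiOOH attacks the exocyclic imide carbonyl selectively and is too weakly basic at 0 °C to epimerise the α-aryl centre, eliminate the β-aryloxy group or cleave the aryl TIPS ethers; sulfite then reduces the peroxy acid.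

Step 9
Reactants: 15 (R)-2-[5-bromo-2,4-bis(triisopropylsilyloxy)phenyl]-3-[3-(triisopropylsilyloxy)phenoxy]propanoic acid
Product: 17 (R)-5'-bromo-7,2',4'-tris(triisopropylsilyloxy)isoflavanone, via mixed trifluoroacetic anhydride 16 (not isolated)
Conditions: (CF3CO)2O, CF3CO2H, CH2Cl2, 0 °C to rt; cold aq. NaHCO3 quench
Reagents that add atoms: none
Why: TFAA turns the acid into the mixed anhydride 16, whose acyl carbon, made acylium-like by TFA, is attacked by the ring A carbon ortho to the ether oxygen and para to the silyloxy group, and loss of a proton from the arenium ion gives the C4 ketone. The closest known reaction type is the intramolecular Friedel–Crafts acylation of 3-aryloxypropanoic acids to chroman-4-ones. Ring C closes as a six-membered ring in a 6-exo-trig mode, the carbonyl oxygen staying outside the new ring and only the C4–C4a bond being formed. No stereocentre is created; the C3 centre from step 7 should be carried through because activation is base-free, so no ketene or enolate can form, and acid-catalysed enolisation is slow at 0 °C. The step needs regioselectivity for the carbon para to OSi over the one between the two oxygens, secured by the bulk of the TIPS group and the para preference of acylation, and C- over O-acylation, secured by the hindered, weakly nucleophilic 2'-silyl ether oxygen and by the absence of a Lewis acid or halide that could strip silicon. Bromine at C5' is inert to the medium, and ring B offers no carbon from which a comparable ring could close.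

Step 10
Reactants: 18 geranyl bromide
Product: 19 (E)-geranyltributylstannane
Conditions: Bu3SnH, LiN(i-Pr)2, THF, 0 °C; then 18, −78 °C
Reagents that add atoms: tributyltin hydride, CCCC[SnH](CCCC)CCCC
Why: SN2 displacement of the primary allylic bromide by tributylstannyllithium at −78 °C should give the linear allylstannane with the E double bond untouched.

Step 11
Reactants: 17 (R)-5'-bromo-7,2',4'-tris(triisopropylsilyloxy)isoflavanone; 19 (E)-geranyltributylstannane
Product: 20 (R)-5'-geranyl-7,2',4'-tris(triisopropylsilyloxy)isoflavanone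
Conditions: Pd(PPh3)4 (5 mol %), toluene, 100 °C, degassed
Reagents that add atoms: none
Why: Migita–Kosugi–Stille coupling of an aryl bromide with an allylstannane, in which oxidative addition, transmetalation and reductive elimination at the less substituted allyl terminus should give the linear (E)-geranyl arene in a neutral, base-free medium that does not enolise C3.

Step 12
Reactants: 20 (R)-5'-geranyl-7,2',4'-tris(triisopropylsilyloxy)isoflavanone
Product: 21 (3R)-3-{5-[(2E)-3,7-dimethylocta-2,6-dien-1-yl]-2,4-dihydroxyphenyl}-7-hydroxychroman-4-one (CNP0142504.1)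
Conditions: HF·pyridine, pyridine, THF, 0 °C to rt
Reagents that add atoms: none
Why: Fluoride-driven cleavage of the three aryl Si–O bonds (silyl ether deprotection) in a pyridine-buffered, weakly acidic medium that should neither enolise C3–H nor protonate the trisubstituted alkenes.

**Compound list**

1 | 2,4-dihydroxyphenylacetic acid | OC(=O)Cc1ccc(O)cc1O | starting material
2 | 2-(5-bromo-2,4-dihydroxyphenyl)acetic acid | OC(=O)Cc1cc(Br)c(O)cc1O | intermediate
3 | triisopropylsilyl 2-[5-bromo-2,4-bis(triisopropylsilyloxy)phenyl]acetate | CC(C)[Si](C(C)C)(C(C)C)OC(=O)Cc1cc(Br)c(O[Si](C(C)C)(C(C)C)C(C)C)cc1O[Si](C(C)C)(C(C)C)C(C)C | intermediate (not isolated)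
4 | 2-[5-bromo-2,4-bis(triisopropylsilyloxy)phenyl]acetic acid | OC(=O)Cc1cc(Br)c(O[Si](C(C)C)(C(C)C)C(C)C)cc1O[Si](C(C)C)(C(C)C)C(C)C | intermediate
5 | (S)-4-benzyl-2-oxazolidinone | O=C1OC[C@H](Cc2ccccc2)N1 | starting material
6 | mixed anhydride of 4 with pivalic acid | CC(C)(C)C(=O)OC(=O)Cc1cc(Br)c(O[Si](C(C)C)(C(C)C)C(C)C)cc1O[Si](C(C)C)(C(C)C)C(C)C | intermediate (not isolated)
7 | (S)-4-benzyl-3-{2-[5-bromo-2,4-bis(triisopropylsilyloxy)phenyl]acetyl}oxazolidin-2-one | O=C1OC[C@H](Cc2ccccc2)N1C(=O)Cc1cc(Br)c(O[Si](C(C)C)(C(C)C)C(C)C)cc1O[Si](C(C)C)(C(C)C)C(C)C | intermediate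
8 | resorcinol | Oc1cccc(O)c1 | starting material
9 | 3-(triisopropylsilyloxy)phenol | Oc1cccc(O[Si](C(C)C)(C(C)C)C(C)C)c1 | intermediate
10 | triisopropyl{3-[(methylsulfanyl)methoxy]phenoxy}silane | CSCOc1cccc(O[Si](C(C)C)(C(C)C)C(C)C)c1 | intermediate
11 | [3-(chloromethoxy)phenoxy]triisopropylsilane | ClCOc1cccc(O[Si](C(C)C)(C(C)C)C(C)C)c1 | intermediate
12 | trichlorotitanium (Z)-enolate of 7 | Cl[Ti](Cl)(Cl)O/C(=C\c1cc(Br)c(O[Si](C(C)C)(C(C)C)C(C)C)cc1O[Si](C(C)C)(C(C)C)C(C)C)N1C(=O)OC[C@@H]1Cc1ccccc1 | intermediate (not isolated)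
13 | (S)-4-benzyl-3-{(R)-2-[5-bromo-2,4-bis(triisopropylsilyloxy)phenyl]-3-[3-(triisopropylsilyloxy)phenoxy]propanoyl}oxazolidin-2-one | Brc1cc([C@@H](C(=O)N2C(=O)OC[C@@H]2Cc2ccccc2)COc2cccc(O[Si](C(C)C)(C(C)C)C(C)C)c2)c(O[Si](C(C)C)(C(C)C)C(C)C)cc1O[Si](C(C)C)(C(C)C)C(C)C | intermediate
14 | (R)-2-[5-bromo-2,4-bis(triisopropylsilyloxy)phenyl]-3-[3-(triisopropylsilyloxy)phenoxy]propaneperoxoic acid | Brc1cc([C@@H](C(=O)OO)COc2cccc(O[Si](C(C)C)(C(C)C)C(C)C)c2)c(O[Si](C(C)C)(C(C)C)C(C)C)cc1O[Si](C(C)C)(C(C)C)C(C)C | intermediate (not isolated)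
15 | (R)-2-[5-bromo-2,4-bis(triisopropylsilyloxy)phenyl]-3-[3-(triisopropylsilyloxy)phenoxy]propanoic acid | Brc1cc([C@@H](C(=O)O)COc2cccc(O[Si](C(C)C)(C(C)C)C(C)C)c2)c(O[Si](C(C)C)(C(C)C)C(C)C)cc1O[Si](C(C)C)(C(C)C)C(C)C | intermediate
16 | mixed anhydride of 15 with trifluoroacetic acid | Brc1cc([C@@H](C(=O)OC(=O)C(F)(F)F)COc2cccc(O[Si](C(C)C)(C(C)C)C(C)C)c2)c(O[Si](C(C)C)(C(C)C)C(C)C)cc1O[Si](C(C)C)(C(C)C)C(C)C | intermediate (not isolated)
17 | (R)-5'-bromo-7,2',4'-tris(triisopropylsilyloxy)isoflavanone | Brc1cc([C@@H]2COc3cc(O[Si](C(C)C)(C(C)C)C(C)C)ccc3C2=O)c(O[Si](C(C)C)(C(C)C)C(C)C)cc1O[Si](C(C)C)(C(C)C)C(C)C | intermediate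
18 | geranyl bromide | CC(C)=CCC/C(C)=C/CBr | starting material
19 | (E)-geranyltributylstannane | CC(C)=CCC/C(C)=C/C[Sn](CCCC)(CCCC)CCCC | intermediate
20 | (R)-5'-geranyl-7,2',4'-tris(triisopropylsilyloxy)isoflavanone | CC(C)=CCC/C(C)=C/Cc1cc([C@@H]2COc3cc(O[Si](C(C)C)(C(C)C)C(C)C)ccc3C2=O)c(O[Si](C(C)C)(C(C)C)C(C)C)cc1O[Si](C(C)C)(C(C)C)C(C)C | intermediate
21 | (3R)-3-{5-[(2E)-3,7-dimethylocta-2,6-dien-1-yl]-2,4-dihydroxyphenyl}-7-hydroxychroman-4-one (CNP0142504.1) | CC(C)=CCC/C(C)=C/Cc1cc([C@@H]2COc3cc(O)ccc3C2=O)c(O)cc1O | target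

**Step count.** Total: 12 steps. Longest linear sequence: 8 steps (1, 2, 3, 7, 8, 9, 11, 12; the resorcinol branch 4, 5, 6, 7, 8, 9, 11, 12 is equally long).

**Steps most likely to fail**

Step 9. Ring closure may be slow because a silyloxy group activates less than an alkoxy group. The 2'-silyl ether oxygen may instead attack the activated carboxyl, with loss of silicon and lactonisation. Prolonged acid contact may erode the C3 configuration through enolisation. The fallback sets out from 15 and returns at 17, and changes the nucleophile to a free phenol and the promoter to BF3·OEt2, as in the classical deoxybenzoin acylation. HF·pyridine in THF should remove the three silyl groups to give (R)-2-(5-bromo-2,4-dihydroxyphenyl)-3-(3-hydroxyphenoxy)propanoic acid F1. Under acid F1 may close reversibly onto the 2'-hydroxyl as (R)-5-bromo-6-hydroxy-3-[(3-hydroxyphenoxy)methyl]benzofuran-2(3H)-one F2. Either is an acyl donor in BF3·OEt2 at 50–60 °C, where the much more electron-rich 3-hydroxyphenoxy ring should be acylated para to its free hydroxyl to give (R)-5'-bromo-7,2',4'-trihydroxyisoflavanone F3. TIPSOTf and 2,6-lutidine in CH2Cl2 at −78 °C should then restore the three silyl ethers and give 17.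

Step 11. Oxidative addition next to the bulky silyloxy group may be sluggish. Allyl transposition (coupling at the tertiary terminus) or E/Z scrambling through π-allyl palladium species may give isomeric side chains. Long heating may epimerise C3. The fallback sets out from 17 and returns at 20, and reverses the polarity of the coupling. (Bu3Sn)2 with Pd(PPh3)4 in toluene at 100 °C should convert the bromide into (R)-5'-(tributylstannyl)-7,2',4'-tris(triisopropylsilyloxy)isoflavanone F4. A Stille coupling of F4 with geranyl bromide 18 (Pd2(dba)3, AsPh3, THF, 50 °C) should then give 20. Oxidative addition of the allylic bromide to zerovalent palladium is fast at this temperature, and aryl transfer normally occurs at the less substituted allyl terminus under neutral conditions.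

Step 7. The chloromethyl ether may ionise and alkylate an electron-rich arene instead of the enolate. The product may lose aryloxide by β-elimination. Facial selectivity may be reduced by the ortho-silyloxy aryl group. The fallback sets out from 7 and returns at 13, and makes the C–C and C–O bonds separately. The same titanium enolate is hydroxymethylated with s-trioxane and a second equivalent of TiCl4 to give (S)-4-benzyl-3-{(R)-2-[5-bromo-2,4-bis(triisopropylsilyloxy)phenyl]-3-hydroxypropanoyl}oxazolidin-2-one F5, with the same facial sense. A Mitsunobu etherification of the primary alcohol with phenol 9 (PPh3, DIAD, toluene, 0 °C) should then give 13. The risk in this fallback is dehydration to the acrylimide, which low temperature and the A1,3 strain that disfavours α-deprotonation should limit.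

**Further compounds**

F1 | step 9 | (R)-2-(5-bromo-2,4-dihydroxyphenyl)-3-(3-hydroxyphenoxy)propanoic acid | Brc1cc([C@@H](C(=O)O)COc2cccc(O)c2)c(O)cc1O
F2 | step 9 | (R)-5-bromo-6-hydroxy-3-[(3-hydroxyphenoxy)methyl]benzofuran-2(3H)-one | O=C1Oc2cc(O)c(Br)cc2[C@@H]1COc1cccc(O)c1
F3 | step 9 | (R)-5'-bromo-7,2',4'-trihydroxyisoflavanone | Brc1cc([C@@H]2COc3cc(O)ccc3C2=O)c(O)cc1O
F4 | step 11 | (R)-5'-(tributylstannyl)-7,2',4'-tris(triisopropylsilyloxy)isoflavanone | CCCC[Sn](CCCC)(CCCC)c1cc([C@@H]2COc3cc(O[Si](C(C)C)(C(C)C)C(C)C)ccc3C2=O)c(O[Si](C(C)C)(C(C)C)C(C)C)cc1O[Si](C(C)C)(C(C)C)C(C)C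
F5 | step 7 | (S)-4-benzyl-3-{(R)-2-[5-bromo-2,4-bis(triisopropylsilyloxy)phenyl]-3-hydroxypropanoyl}oxazolidin-2-one | Brc1cc([C@@H](C(=O)N2C(=O)OC[C@@H]2Cc2ccccc2)CO)c(O[Si](C(C)C)(C(C)C)C(C)C)cc1O[Si](C(C)C)(C(C)C)C(C)C
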